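**Strategy.** The route disconnects the ring oxygen of ring D: both of its bonds, O–C(lactol) and O–C(=O), are made last by inserting oxygen into a four-membered ketone fused to ring B. The step exploits that the lactol carbon (the CH(OH) of ring D, on the ring-B carbon next to the diaryl-ether oxygen), labile in the target, is a configurationally fixed siloxy carbinol once that oxygen is absent. One Baeyer–Villiger operation expands the cyclobutenone to ring D, places the lactone carbonyl beside the ring-B phenol and relays the carbinol configuration with retention into a silyl acetal. The precursor is the tris-TBS depsidone carrying a ring-B-fused (S)-2-siloxybenzocyclobutenone.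

Key step: step 18

Remark (ring positions and abbreviations): ring A is the methoxy-bearing arene; going round, it carries OMe, H, CH3, the ring-C carbonyl carbon, the diaryl-ether oxygen and the ring-A phenol. Ring B carries in sequence the diaryl-ether oxygen, the ring-C ester oxygen, CH3, the ring-B phenol, the phenol-side fusion carbon (which bears the lactone or ketone carbon) and the ether-side fusion carbon (which bears the lactol or carbinol carbon). Ring C is the seven-membered lactone, ring D the five-membered lactol ring. In the four-membered ring, C-1 sits on the phenol-side fusion carbon and C-2 on the ether-side fusion carbon. TBS = tert-butyldimethylsilyl, Bn = benzyl.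

Remark (assumption): the free lactol can equilibrate with its open formyl acid; it is assumed that the (R) form persists when the last step and the isolation are kept cold and free of base.

Remark (descriptors): one and the same spatial arrangement at the carbon on the ether-side fusion carbon is (S) in the siloxy compounds and (R) in the target, only because the priority order changes; for a racemate the SMILES shows one enantiomer.

Step 1
Reactants: 1 creosol (2-methoxy-4-methylphenol)
Product: 2 2-bromo-6-methoxy-4-methylphenol
Conditions: NBS, i-Pr2NH (cat.), CH2Cl2, 0 °C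
Reagents that add atoms: N-bromosuccinimide, O=C1CCC(=O)N1Br
Why: Amine-mediated electrophilic aromatic bromination of a phenol goes ortho to the hydroxyl, and with the para position blocked by methyl only the position next to the hydroxyl is open to it.

Step 2
Reactants: 2 2-bromo-6-methoxy-4-methylphenol
Product: 3 2-(benzyloxy)-1-bromo-3-methoxy-5-methylbenzene
Conditions: BnBr, K2CO3, DMF, rt
Reagents that add atoms: benzyl bromide, BrCc1ccccc1
Why: Williamson ether synthesis on a phenoxide caps the hydroxyl so that the methoxy group alone directs the next substitution.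

Step 3
Reactants: 3 2-(benzyloxy)-1-bromo-3-methoxy-5-methylbenzene
Product: 4 3-(benzyloxy)-2-bromo-4-methoxy-6-methylbenzaldehyde
Conditions: Cl2CHOMe, SnCl4, CH2Cl2, −20 → 0 °C; then H2O
Reagents that add atoms: dichloromethyl methyl ether, COC(Cl)Cl; water, O
Why: Rieche formylation should enter para to the methoxy group and ortho to methyl, the pattern of 3,4-dialkoxytoluenes, while the benzyloxy group is meta to both open positions and the mild Lewis acid at low temperature spares the benzyl ether.

Step 4
Reactants: 4 3-(benzyloxy)-2-bromo-4-methoxy-6-methylbenzaldehyde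
Product: 5 3-(benzyloxy)-2-bromo-4-methoxy-6-methylbenzoic acid
Conditions: NaClO2, NaH2PO4, 2-methyl-2-butene, t-BuOH–H2O, rt
Reagents that add atoms: sodium chlorite, [Na+].[O-]Cl=O
Why: Pinnick oxidation converts even doubly flanked aryl aldehydes to acids, and the alkene scavenger keeps hypochlorite from chlorinating the electron-rich ring.

Step 5
Reactants: 6 2,4-dihydroxy-3-methylbenzaldehyde
Product: 7 2,4-bis(benzyloxy)-3-methylbenzaldehyde
Conditions: BnBr, K2CO3, DMF, 60 °C
Reagents that add atoms: benzyl bromide, BrCc1ccccc1
Why: Double Williamson ether synthesis, with excess bromide and warming so that the hydrogen-bonded 2-hydroxyl is also alkylated.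

Step 6
Reactants: 7 2,4-bis(benzyloxy)-3-methylbenzaldehyde
Product: 9 2,4-bis(benzyloxy)-3-methylphenol, via aryl formate 8 (not isolated)
Conditions: mCPBA, CH2Cl2, 0 °C → rt; then K2CO3 (cat.), MeOH, rt
Reagents that add atoms: 3-chloroperbenzoic acid, OOC(=O)c1cccc(Cl)c1
Why: Dakin-type Baeyer–Villiger oxidation of an aldehyde with ortho and para alkoxy groups proceeds by aryl migration to the formate, which is methanolysed to the phenol whose oxygen becomes the diaryl-ether oxygen.

Step 7
Reactants: 9 2,4-bis(benzyloxy)-3-methylphenol
Product: 10 3,5-bis(benzyloxy)-2-hydroxy-4-methylbenzaldehyde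
Conditions: MgCl2, Et3N, (CH2O)n, MeCN, reflux
Reagents that add atoms: formaldehyde (from paraformaldehyde), C=O
Why: Magnesium-mediated ortho-formylation (Casnati–Skattebøl) delivers the formyl group only ortho to the free phenol, and the single open ortho position is the future ether-side fusion carbon of ring B.

Step 8
Reactants: 5 3-(benzyloxy)-2-bromo-4-methoxy-6-methylbenzoic acid; 10 3,5-bis(benzyloxy)-2-hydroxy-4-methylbenzaldehyde
Product: 11 3-(benzyloxy)-2-[2,4-bis(benzyloxy)-6-formyl-3-methylphenoxy]-4-methoxy-6-methylbenzoic acid
Conditions: CuI (cat.), Cs2CO3, pyridine–DMF, 110 °C; then aq. HCl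
Reagents that add atoms: none
Why: Ullmann diaryl ether synthesis, in which the ortho-carboxylate of 5 binds copper and activates the C–Br bond, the classical entry to 2-aryloxybenzoic acids with flanking substituents.

Step 9
Reactants: 11 3-(benzyloxy)-2-[2,4-bis(benzyloxy)-6-formyl-3-methylphenoxy]-4-methoxy-6-methylbenzoic acid
Product: 12 3-(benzyloxy)-2-[2,4-bis(benzyloxy)-6-(hydroxymethyl)-3-methylphenoxy]-4-methoxy-6-methylbenzoic acid
Conditions: NaBH4, THF–MeOH, 0 °C; then aq. citric acid
Reagents that add atoms: none
Why: Chemoselective borohydride reduction takes the aldehyde to the benzylic alcohol and leaves the carboxylate untouched.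

Step 10
Reactants: 12 3-(benzyloxy)-2-[2,4-bis(benzyloxy)-6-(hydroxymethyl)-3-methylphenoxy]-4-methoxy-6-methylbenzoic acid
Product: 14 3-(benzyloxy)-2-{2,4-bis(benzyloxy)-6-[(tert-butyldimethylsilyloxy)methyl]-3-methylphenoxy}-4-methoxy-6-methylbenzoic acid, via bis-silylated ester 13 (not isolated)
Conditions: TBSCl, imidazole, DMF, rt; then K2CO3 (cat.), THF–H2O, rt
Reagents that add atoms: tert-butyldimethylsilyl chloride, CC(C)(C)[Si](C)(C)Cl
Why: Silylation caps the primary alcohol and transiently the acid, and the far more labile silyl ester is hydrolysed selectively, so the alcohol cannot compete in the later lactonisation.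

Step 11
Reactants: 14 3-(benzyloxy)-2-{2,4-bis(benzyloxy)-6-[(tert-butyldimethylsilyloxy)methyl]-3-methylphenoxy}-4-methoxy-6-methylbenzoic acid
Product: 15 2-{6-[(tert-butyldimethylsilyloxy)methyl]-2,4-dihydroxy-3-methylphenoxy}-3-hydroxy-4-methoxy-6-methylbenzoic acid
Conditions: H2 (1 atm), Pd/C, EtOAc, rt
Reagents that add atoms: none
Why: Catalytic hydrogenolysis removes the three aryl benzyl ethers much faster than it attacks the flanked benzylic silyl ether, and neutral ethyl acetate avoids acid that would promote that cleavage.

Step 12
Reactants: 15 2-{6-[(tert-butyldimethylsilyloxy)methyl]-2,4-dihydroxy-3-methylphenoxy}-3-hydroxy-4-methoxy-6-methylbenzoic acid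
Product: 16 depsidone diphenol (ring C closed between the ring-A carboxyl and the ring-B oxygen ortho to the ether bridge; both phenols free; ring B carries CH2OTBS on the ether-side fusion carbon and H on the phenol-side fusion carbon)
Conditions: DCC, DMAP (cat.), CH2Cl2 (2 mM), 0 °C → rt
Reagents that add atoms: none
Why: Steglich-type lactonisation is regioselective by geometry, since only the ring-B hydroxyl ortho to the ether bridge can reach the activated acid to close the seven-membered ring, and high dilution suppresses intermolecular acylation of the other phenols.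

Step 13
Reactants: 16 depsidone diphenol
Product: 17 formyl depsidone diphenol (CHO on the phenol-side fusion carbon, CH2OTBS on the ether-side fusion carbon, both phenols free)
Conditions: MgCl2, Et3N, (CH2O)n, THF, reflux
Reagents that add atoms: formaldehyde (from paraformaldehyde), C=O
Why: Magnesium-mediated ortho-formylation (Casnati–Skattebøl) can only reach the single free ring-B carbon, because both ortho positions of the ring-A phenol are substituted, and the doubly flanked ring-C carbonyl resists the methanol released.

Step 14
Reactants: 17 formyl depsidone diphenol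
Product: 18 formyl depsidone tris-silyl ether (both phenols as TBS ethers, CH2OTBS on the ether-side fusion carbon)
Conditions: TBSOTf, 2,6-lutidine, CH2Cl2, 0 °C
Reagents that add atoms: tert-butyldimethylsilyl triflate, CC(C)(C)[Si](C)(C)OS(=O)(=O)C(F)(F)F
Why: Silyl triflate silylation caps both hindered phenols, which removes the excited-state proton transfer of the salicylaldehyde that would quench the next step and protects the phenols from the later oxidants.

Step 15
Reactants: 18 formyl depsidone tris-silyl ether
Product: 19 racemic trans-benzocyclobutenol (four-membered ring fused to ring B; C-1 = CH(OH), C-2 = CH(OTBS), OH and OTBS trans)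
Conditions: hν (365 nm), degassed benzene (5 mM), 15 °C
Reagents that add atoms: none
Why: Photoenolisation by 1,5-hydrogen transfer from the siloxymethyl group to the excited formyl oxygen gives the E,E-hydroxy-o-quinodimethane, whose thermal conrotatory 4π electrocyclisation sets both new stereocentres trans to each other as a racemate, while 365 nm light excites only the aryl aldehyde.

Step 16
Reactants: 19 racemic trans-benzocyclobutenol
Product: 20 (1S,2S)-trans-benzocyclobutenol
Conditions: (S)-benzotetramisole (10 mol%), (i-PrCO)2O (0.6 equiv), i-Pr2NEt, CHCl3, 0 °C, to about 55% conversion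
Reagents that add atoms: none
Why: Kinetic resolution by enantioselective acyl transfer to a benzylic carbinol, in which the (S)-catalyst is expected by the cation–π stacking model to acylate the (1R,2R) enantiomer and so leave the (1S,2S) alcohol with both stereocentres fixed in absolute terms, the antipodal catalyst being available should the sense prove reversed.

Step 17
Reactants: 20 (1S,2S)-trans-benzocyclobutenol
Product: 21 (S)-siloxybenzocyclobutenone (ketone carbon on the phenol-side fusion carbon, (S)-CH(OTBS) on the ether-side fusion carbon, both phenols as TBS ethers)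
Conditions: Dess–Martin periodinane, NaHCO3, CH2Cl2, 0 °C → rt
Reagents that add atoms: none
Why: Dess–Martin oxidation works under non-basic conditions that avoid alkoxide-triggered opening of the four-membered ring, and the remaining stereocentre cannot epimerise because its enol would be an antiaromatic benzocyclobutadiene.

Step 18
Reactants: 21 (S)-siloxybenzocyclobutenone
Product: 22 tris-silyl ether of the target (ring D closed, lactol carbon as (S)-configured O-TBS acetal, both phenols as TBS ethers)
Conditions: mCPBA, NaHCO3, CH2Cl2, 0 °C
Reagents that add atoms: 3-chloroperbenzoic acid, OOC(=O)c1cccc(Cl)c1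
Why: Proposed new method: the peracid adds to the strained ketone carbon to give a tetrahedral peroxy (Criegee) adduct, and the benzylic siloxy-bearing sp3 carbon then shifts from carbon to oxygen as 3-chlorobenzoate leaves, so that the new oxygen lies between C(=O) and CH(OTBS). The closest known reaction type is the regioselective, stereoretentive Baeyer–Villiger oxidation of α-alkoxy- and α-siloxycyclobutanones to γ-lactone acetals, which has not been shown for an arene-fused cyclobutenone of this kind. Ring D is not closed by a cyclisation but arises by one-atom ring expansion, a 1,2-shift of a ring bond that turns the four-membered ring into the five-membered one and is driven by release of strain. The stereocentre is relayed, not created: the migrating carbon keeps its configuration because the shift is suprafacial, so the resolved carbinol of 21 fixes the silyl acetal of 22. The step needs regioselectivity (sp3 carbon against the ring-B aryl carbon) and chemoselectivity (ketone against the arenes and the ring-C lactone); the oxygen lone pair and the benzylic position raise the migratory aptitude of the siloxy carbon, in-plane migration of the fused aryl carbon is geometrically disfavoured, and the silyl caps keep the phenols from peracid oxidation. The bicarbonate buffer protects the acid-labile silyl acetal from 3-chlorobenzoic acid.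

Step 19
Reactants: 22 tris-silyl ether of the target
Product: 23 CNP0211607.1, the (R)-lactol depsidone
Conditions: HF·pyridine, pyridine, THF, 0 °C
Reagents that add atoms: none
Why: Fluoride-mediated desilylation attacks silicon only, so the two aryl silyl ethers and the silyl acetal are cleaved without touching a C–O bond of the lactol carbon, whose configuration is kept under cold, non-basic conditions.

**Compound list**

1 | creosol (2-methoxy-4-methylphenol) | COc1cc(C)ccc1O | starting material
2 | 2-bromo-6-methoxy-4-methylphenol | COc1cc(C)cc(Br)c1O | intermediate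
3 | 2-(benzyloxy)-1-bromo-3-methoxy-5-methylbenzene | COc1cc(C)cc(Br)c1OCc1ccccc1 | intermediate
4 | 3-(benzyloxy)-2-bromo-4-methoxy-6-methylbenzaldehyde | COc1cc(C)c(C=O)c(Br)c1OCc1ccccc1 | intermediate
5 | 3-(benzyloxy)-2-bromo-4-methoxy-6-methylbenzoic acid | COc1cc(C)c(C(=O)O)c(Br)c1OCc1ccccc1 | intermediate
6 | 2,4-dihydroxy-3-methylbenzaldehyde | Cc1c(O)ccc(C=O)c1O | starting material
7 | 2,4-bis(benzyloxy)-3-methylbenzaldehyde | Cc1c(OCc2ccccc2)ccc(C=O)c1OCc1ccccc1 | intermediate
8 | 2,4-bis(benzyloxy)-3-methylphenyl formate (not isolated) | Cc1c(OCc2ccccc2)ccc(OC=O)c1OCc1ccccc1 | intermediate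
9 | 2,4-bis(benzyloxy)-3-methylphenol | Cc1c(OCc2ccccc2)ccc(O)c1OCc1ccccc1 | intermediate
10 | 3,5-bis(benzyloxy)-2-hydroxy-4-methylbenzaldehyde | Cc1c(OCc2ccccc2)cc(C=O)c(O)c1OCc1ccccc1 | intermediate
11 | 3-(benzyloxy)-2-[2,4-bis(benzyloxy)-6-formyl-3-methylphenoxy]-4-methoxy-6-methylbenzoic acid | COc1cc(C)c(C(=O)O)c(Oc2c(C=O)cc(OCc3ccccc3)c(C)c2OCc2ccccc2)c1OCc1ccccc1 | intermediate
12 | 3-(benzyloxy)-2-[2,4-bis(benzyloxy)-6-(hydroxymethyl)-3-methylphenoxy]-4-methoxy-6-methylbenzoic acid | COc1cc(C)c(C(=O)O)c(Oc2c(CO)cc(OCc3ccccc3)c(C)c2OCc2ccccc2)c1OCc1ccccc1 | intermediate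
13 | TBS ester of 14 (bis-silylated, not isolated) | COc1cc(C)c(C(=O)O[Si](C)(C)C(C)(C)C)c(Oc2c(CO[Si](C)(C)C(C)(C)C)cc(OCc3ccccc3)c(C)c2OCc2ccccc2)c1OCc1ccccc1 | intermediate
14 | 3-(benzyloxy)-2-{2,4-bis(benzyloxy)-6-[(tert-butyldimethylsilyloxy)methyl]-3-methylphenoxy}-4-methoxy-6-methylbenzoic acid | COc1cc(C)c(C(=O)O)c(Oc2c(CO[Si](C)(C)C(C)(C)C)cc(OCc3ccccc3)c(C)c2OCc2ccccc2)c1OCc1ccccc1 | intermediate
15 | 2-{6-[(tert-butyldimethylsilyloxy)methyl]-2,4-dihydroxy-3-methylphenoxy}-3-hydroxy-4-methoxy-6-methylbenzoic acid | COc1cc(C)c(C(=O)O)c(Oc2c(CO[Si](C)(C)C(C)(C)C)cc(O)c(C)c2O)c1O | intermediate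
16 | depsidone diphenol (both phenols free, H on the phenol-side fusion carbon, CH2OTBS on the ether-side fusion carbon) | COc1cc(C)c2c(c1O)Oc1c(CO[Si](C)(C)C(C)(C)C)cc(O)c(C)c1OC2=O | intermediate
17 | formyl depsidone diphenol (CHO on the phenol-side fusion carbon) | COc1cc(C)c2c(c1O)Oc1c(CO[Si](C)(C)C(C)(C)C)c(C=O)c(O)c(C)c1OC2=O | intermediate
18 | formyl depsidone tris-silyl ether | COc1cc(C)c2c(c1O[Si](C)(C)C(C)(C)C)Oc1c(CO[Si](C)(C)C(C)(C)C)c(C=O)c(O[Si](C)(C)C(C)(C)C)c(C)c1OC2=O | intermediate
19 | racemic trans-benzocyclobutenol (one enantiomer drawn) | COc1cc(C)c2c(c1O[Si](C)(C)C(C)(C)C)Oc1c(c(C)c(O[Si](C)(C)C(C)(C)C)c3c1[C@H](O[Si](C)(C)C(C)(C)C)[C@H]3O)OC2=O | intermediate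
20 | (1S,2S)-trans-benzocyclobutenol (C-1 = CH(OH), C-2 = CH(OTBS)) | COc1cc(C)c2c(c1O[Si](C)(C)C(C)(C)C)Oc1c(c(C)c(O[Si](C)(C)C(C)(C)C)c3c1[C@H](O[Si](C)(C)C(C)(C)C)[C@H]3O)OC2=O | intermediate
21 | (S)-siloxybenzocyclobutenone, tris-silyl depsidone | COc1cc(C)c2c(c1O[Si](C)(C)C(C)(C)C)Oc1c(c(C)c(O[Si](C)(C)C(C)(C)C)c3c1[C@H](O[Si](C)(C)C(C)(C)C)C3=O)OC2=O | intermediate
22 | tris-silyl ether of the target, (S)-silyl acetal | COc1cc(C)c2c(c1O[Si](C)(C)C(C)(C)C)Oc1c(c(C)c(O[Si](C)(C)C(C)(C)C)c3c1[C@H](O[Si](C)(C)C(C)(C)C)OC3=O)OC2=O | intermediate
23 | CNP0211607.1, (R)-lactol | COc1cc(C)c2c(c1O)Oc1c(c(C)c(O)c3c1[C@H](O)OC3=O)OC2=O | target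

**Step count.** Total: 19 steps. Longest linear sequence: 16 steps (steps 1–4, then 8–19).

**Steps most likely to fail**

Step 18. The ring-B aryl carbon may migrate in place of the siloxy carbon, the peracid may attack the electron-rich rings, or the silyl acetal may be lost to acid. The fallback uses known reactions only and sets out from 21. Dilute aqueous HCl in THF–MeCN at 0 °C removes the carbinol silyl group, which is far more acid-labile than the aryl silyl ethers, to give the (S)-hydroxy ketone F1. Glycol-type cleavage of this α-ketol with NaIO4 in aqueous THF gives the ring-B formyl carboxylic acid, which should close at once to the racemic bis-silyl lactol F2. Silylation (TBSCl, imidazole, DMF) should give the racemic silyl acetal F3, which is configurationally stable and is resolved by preparative chromatography on a chiral stationary phase. The (R)-silyl acetal F4 is discarded and the route is rejoined at 22. Because the cleavage erases the configuration, unresolved ketone serves equally well here.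

Step 8. C–O bond formation between two doubly ortho-substituted partners may be too slow with the chelated, electron-poor phenoxide of 10, so that protodebromination of 5 takes over. The fallback recasts the partners, setting out from 10 and 4. NaBH4 reduces 10 to the salicyl alcohol F5. Both hydroxyls are silylated (TBSCl, imidazole) to the bis-silyl ether F6, and K2CO3 in MeOH cleaves only the aryl silyl ether to give the electron-rich, unchelated silyloxymethyl phenol F7. This is coupled with bromo aldehyde 4, whose ortho-formyl group now activates the bromide (CuI, picolinic acid, K3PO4, DMSO, 90 °C), to give the diaryl ether aldehyde F8. Pinnick oxidation then rejoins the route at 14.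

Step 16. The acyl-transfer catalyst may discriminate poorly between the enantiomers of the hindered carbinol, or acylate it too slowly. The fallback moves the resolution to the ketone and sets out from 19. Dess–Martin oxidation gives the racemic ketone F9. A partial Corey–Bakshi–Shibata reduction ((S)-2-methyl-CBS-oxazaborolidine, BH3·SMe2 as the limiting reagent, THF, −30 °C) should consume the (R)-ketone in the matched sense, hydride arriving anti to the siloxy group, to give the cis-(1S,2R)-alcohol F10. The mismatched (S)-ketone is recovered and separated on silica; it is 21, where the route is rejoined.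

**Further compounds**

F1 | step 18 | (S)-hydroxy ketone (carbinol silyl group removed from 21) | COc1cc(C)c2c(c1O[Si](C)(C)C(C)(C)C)Oc1c(c(C)c(O[Si](C)(C)C(C)(C)C)c3c1[C@H](O)C3=O)OC2=O
F2 | step 18 | racemic bis-silyl lactol (both phenols as TBS ethers, free lactol OH) | COc1cc(C)c2c(c1O[Si](C)(C)C(C)(C)C)Oc1c(c(C)c(O[Si](C)(C)C(C)(C)C)c3c1C(O)OC3=O)OC2=O
F3 | step 18 | racemic silyl acetal (racemate of 22) | COc1cc(C)c2c(c1O[Si](C)(C)C(C)(C)C)Oc1c(c(C)c(O[Si](C)(C)C(C)(C)C)c3c1C(O[Si](C)(C)C(C)(C)C)OC3=O)OC2=O
F4 | step 18 | (R)-silyl acetal (enantiomer of 22) | COc1cc(C)c2c(c1O[Si](C)(C)C(C)(C)C)Oc1c(c(C)c(O[Si](C)(C)C(C)(C)C)c3c1[C@@H](O[Si](C)(C)C(C)(C)C)OC3=O)OC2=O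
F5 | step 8 | 2,4-bis(benzyloxy)-6-(hydroxymethyl)-3-methylphenol | Cc1c(OCc2ccccc2)cc(CO)c(O)c1OCc1ccccc1
F6 | step 8 | bis-silyl ether of F5 | Cc1c(OCc2ccccc2)cc(CO[Si](C)(C)C(C)(C)C)c(O[Si](C)(C)C(C)(C)C)c1OCc1ccccc1
F7 | step 8 | 2,4-bis(benzyloxy)-6-[(tert-butyldimethylsilyloxy)methyl]-3-methylphenol | Cc1c(OCc2ccccc2)cc(CO[Si](C)(C)C(C)(C)C)c(O)c1OCc1ccccc1
F8 | step 8 | 3-(benzyloxy)-2-{2,4-bis(benzyloxy)-6-[(tert-butyldimethylsilyloxy)methyl]-3-methylphenoxy}-4-methoxy-6-methylbenzaldehyde | COc1cc(C)c(C=O)c(Oc2c(CO[Si](C)(C)C(C)(C)C)cc(OCc3ccccc3)c(C)c2OCc2ccccc2)c1OCc1ccccc1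
F9 | step 16 | racemic siloxybenzocyclobutenone (racemate of 21) | COc1cc(C)c2c(c1O[Si](C)(C)C(C)(C)C)Oc1c(c(C)c(O[Si](C)(C)C(C)(C)C)c3c1C(O[Si](C)(C)C(C)(C)C)C3=O)OC2=O
F10 | step 16 | cis-(1S,2R)-benzocyclobutenol | COc1cc(C)c2c(c1O[Si](C)(C)C(C)(C)C)Oc1c(c(C)c(O[Si](C)(C)C(C)(C)C)c3c1[C@@H](O[Si](C)(C)C(C)(C)C)[C@H]3O)OC2=O
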